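**Plan**

- Numbering: trione core C1 (benzoyl), C2(=O), C3, C4(=O), C5 (geranyl), C6, C7, C8 (Me2), C9(=O); cyclopentane C3–Ca(H2)–Cb(H)(CMe2OH)–Cc(Me2)–Cd(H); Ce(H2) joins Cd to C7.
- Retrosynthesis: cut C3–Cd, Cb–Cc and C–OH to a spiro(2-isopropenylcyclopropane) (C3, Ca, Cb) on a bicyclo[3.3.1]nonane-2,4,9-trione with an endo C7 prenyl group (Ce–Cd=Cc). Then cut C1–benzoyl, C1–C2 (Claisen), C5–geranyl and C5–C4, back to cyclohexanone 7 and cyclopropane acid 13.
- Forward: cyclohexanone ring (Michael/aldol, two cuprate additions); C5 acylation and geranylation; trione ring by Claisen closure (bicyclo[3.3.1] core); bridgehead benzoylation; then one radical cascade closes the seven-membered ring of the homoadamantane and enlarges the three-membered ring to the cyclopentane while setting the tertiary OH.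
- Enabling feature: C3 lies between the C2 and C4 ketones, and Cb carries the C3 unit that becomes CMe2OH. A radical on that unit opens the C3–Cb bond to a 1,3-diketone-stabilised C3 radical lying under the endo prenyl group; insertion of Cd–Cc closes the ring again, two atoms larger.
- Stereochemistry: C7 from (S)-diarylprolinol catalysis; C5 by alkylation anti to the C7 substituent; C1 by the bridged ring closure; C3, Cd and Cb in the cascade (cage geometry, alkene turned away from the C8 methyls, exo face). The cyclopropane is a diastereomer mixture that converges.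

Key step: step 14

Remark: 5-methylhex-4-enal is taken as a commercial aldehyde. The cyclopropane fragment is used racemic and carried as a diastereomer mixture, because both of its stereocentres are erased when the ring opens in step 14.

Step 1
Reactants: 1 5-methylhex-4-enal; 2 but-3-en-2-one
Product: 3 (S)-2-(3-methylbut-2-en-1-yl)-5-oxohexanal
Conditions: (S)-α,α-diphenylprolinol TMS ether (10 mol %), ethyl 3,4-dihydroxybenzoate (20 mol %), neat, 4 °C
Reagents that add atoms: none
Why: Enamine-catalysed Michael addition of an aldehyde to an enone; the diarylcarbinol group of the (S)-catalyst shields one face of the anti E-enamine, so the enone should add to the other face and give the (S)-aldehyde.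

Step 2
Reactants: 3 (S)-2-(3-methylbut-2-en-1-yl)-5-oxohexanal
Product: 4 (S)-4-(3-methylbut-2-en-1-yl)cyclohex-2-en-1-one
Conditions: LiOH, i-PrOH, rt
Reagents that add atoms: none
Why: Intramolecular aldol condensation of the methyl ketone onto the aldehyde (second stage of a Robinson annulation); the stereocentre should survive the mild base and becomes C4 of the enone.

Step 3
Reactants: 4 (S)-4-(3-methylbut-2-en-1-yl)cyclohex-2-en-1-one
Product: 5 trimethyl{[(3S,4S)-3-methyl-4-(3-methylbut-2-en-1-yl)cyclohex-1-en-1-yl]oxy}silane
Conditions: Me2CuLi, TMSCl, THF, −78 °C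
Reagents that add atoms: lithium dimethylcuprate, [Li+].C[Cu-]C; chlorotrimethylsilane, C[Si](C)(C)Cl
Why: Cuprate 1,4-addition with silyl trapping gives the regiodefined silyl enol ether; methyl should add trans to the C4 substituent, at a centre that is removed again in step 4.

Step 4
Reactants: 5 trimethyl{[(3S,4S)-3-methyl-4-(3-methylbut-2-en-1-yl)cyclohex-1-en-1-yl]oxy}silane
Product: 6 (S)-3-methyl-4-(3-methylbut-2-en-1-yl)cyclohex-2-en-1-one
Conditions: Pd(OAc)2 (1.1 equiv), MeCN, rt
Reagents that add atoms: none
Why: Saegusa–Ito oxidation of the silyl enol ether re-forms the enone on the methylated side; the trisubstituted prenyl alkene should be inert to Pd(II) here.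

Step 5
Reactants: 6 (S)-3-methyl-4-(3-methylbut-2-en-1-yl)cyclohex-2-en-1-one
Product: 7 (S)-3,3-dimethyl-4-(3-methylbut-2-en-1-yl)cyclohexan-1-one
Conditions: Me2CuLi, Et2O, −20 → 0 °C; aq. NH4Cl
Reagents that add atoms: lithium dimethylcuprate, [Li+].C[Cu-]C
Why: A second cuprate 1,4-addition builds the gem-dimethyl carbon next to the prenyl-bearing stereocentre, which is not touched.

Step 6
Reactants: 8 dimethyl malonate; 9 2-methyl-2-vinyloxirane (racemic)
Product: 10 dimethyl 2-[(2E)-4-hydroxy-3-methylbut-2-en-1-yl]malonate
Conditions: Pd(PPh3)4 (2 mol %), THF, rt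
Reagents that add atoms: none
Why: Tsuji–Trost 1,4-opening of the vinyl epoxide; the malonate attacks the unsubstituted terminus of the π-allyl complex, which fixes the connectivity CH2–CH=C(Me)–CH2OH needed for an isopropenyl (not methyl/vinyl) cyclopropane.

Step 7
Reactants: 10 dimethyl 2-[(2E)-4-hydroxy-3-methylbut-2-en-1-yl]malonate
Product: 12 dimethyl 2-(prop-1-en-2-yl)cyclopropane-1,1-dicarboxylate (racemic), via allylic mesylate 11 (not isolated)
Conditions: MsCl, Et3N, CH2Cl2, 0 °C; then NaH, THF, 0 °C → rt
Reagents that add atoms: methanesulfonyl chloride, CS(=O)(=O)Cl (kept only in 11)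
Why: Intramolecular SN2' alkylation (3-exo-trig) of the malonate anion, the second stage of the classical malonate/1,4-dihalobut-2-ene vinylcyclopropane synthesis; a malonate cannot O-alkylate and the product is racemic.

Step 8
Reactants: 12 dimethyl 2-(prop-1-en-2-yl)cyclopropane-1,1-dicarboxylate
Product: 13 1-(methoxycarbonyl)-2-(prop-1-en-2-yl)cyclopropane-1-carboxylic acid (racemic)
Conditions: KOH (1.0 equiv), MeOH, 0 °C → rt; then aq. HCl
Reagents that add atoms: potassium hydroxide, [K+].[OH-]
Why: Mono-saponification of a geminal diester stops after one ester because the carboxylate deactivates the second; which ester reacts (probably the one trans to isopropenyl) is of no consequence later.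

Step 9
Reactants: 13 1-(methoxycarbonyl)-2-(prop-1-en-2-yl)cyclopropane-1-carboxylic acid
Product: 14 methyl 1-(1H-benzotriazol-1-ylcarbonyl)-2-(prop-1-en-2-yl)cyclopropane-1-carboxylate
Conditions: SOCl2 (1 equiv), 1H-benzotriazole (4 equiv), CH2Cl2, rt
Reagents that add atoms: 1H-benzotriazole, c1ccc2[nH]nnc2c1
Why: Formation of an N-acylbenzotriazole, a stable acyl donor that C-acylates ketone enolates; excess benzotriazole buffers the HCl so that the activated cyclopropane is not opened.

Step 10
Reactants: 7 (S)-3,3-dimethyl-4-(3-methylbut-2-en-1-yl)cyclohexan-1-one; 14 methyl 1-(1H-benzotriazol-1-ylcarbonyl)-2-(prop-1-en-2-yl)cyclopropane-1-carboxylate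
Product: 15 methyl 1-{[(5R)-4,4-dimethyl-5-(3-methylbut-2-en-1-yl)-2-oxocyclohexyl]carbonyl}-2-(prop-1-en-2-yl)cyclopropane-1-carboxylate (enolised β-diketone; ring C1 and cyclopropane centres as mixtures)
Conditions: 7, LiHMDS (2.2 equiv), THF, −78 °C; then 14, −78 → 0 °C; aq. NH4Cl
Reagents that add atoms: none
Why: Regioselective C-acylation (crossed Claisen type) of the kinetic enolate, formed at the CH2 remote from the CMe2 group, by the N-acylbenzotriazole gives the 2-acylcyclohexanone; the new CH is an enolised β-diketone centre and needs no control.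

Step 11
Reactants: 15 the 2-acylcyclohexanone from step 10; 16 geranyl bromide
Product: 17 methyl 1-{[(1S,5R)-1-[(2E)-3,7-dimethylocta-2,6-dien-1-yl]-4,4-dimethyl-5-(3-methylbut-2-en-1-yl)-2-oxocyclohexyl]carbonyl}-2-(prop-1-en-2-yl)cyclopropane-1-carboxylate (acyl group cis to the prenyl group; cyclopropane centres as mixture)
Conditions: K2CO3, acetone, 40 °C
Reagents that add atoms: none
Why: C-alkylation of the cyclic β-diketone enolate by an allylic bromide creates the quaternary carbon; axial attack on the half-chair enolate with the prenyl group equatorial should place geranyl trans to prenyl and the acyl group cis to it, the opposite face being hindered by the axial methyl of the CMe2 group.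

Step 12
Reactants: 17 the geranylated diketo ester from step 11
Product: 18 5-[(2E)-3,7-dimethylocta-2,6-dien-1-yl]-8,8-dimethyl-7-(3-methylbut-2-en-1-yl)-2'-(prop-1-en-2-yl)spiro[bicyclo[3.3.1]nonane-3,1'-cyclopropane]-2,4,9-trione (H at C1; C7 prenyl endo, on the side of the C2–C3–C4 bridge; four cyclopropane diastereomers)
Conditions: LDA (2.2 equiv), THF, −78 → 0 °C; aq. NH4Cl
Reagents that add atoms: none
Why: Intramolecular Claisen (Dieckmann-type) condensation of the only enolisable position (CH2 next to CMe2) onto the cyclopropane methyl ester closes the trione ring 1,3-diaxially, with the cyclopropane blocking the carbon between the two new ketones; the C1 configuration follows from the bridge, and the second equivalent of base should hold the product as its bridgehead anion against retro-Claisen opening.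

Step 13
Reactants: 18 the spiro-trione from step 12; 19 benzoyl chloride
Product: 20 1-benzoyl derivative of 18 (benzoyl at bridgehead C1; four cyclopropane diastereomers)
Conditions: LiTMP (1.3 equiv), THF, −78 °C; then PhCOCl, −78 → −40 °C
Reagents that add atoms: none
Why: Bridgehead deprotonation between the C2 and C9 ketones followed by C-acylation, a known tactic for bicyclo[3.3.1]nonane-2,4,9-triones; C1–H is the only acidic hydrogen, O-acylation would need a bridgehead enol ester, and the bridgehead geometry is retained.

Step 14
Reactants: 20 the 1-benzoyl spiro(isopropenylcyclopropane) trione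
Product: 22 CNP0164095.1, via tertiary hydroperoxide 21 (not isolated)
Conditions: Mn(dpm)3 (15 mol %), PhSiH3 (1.5 equiv), 5% O2 in N2 (1 atm), i-PrOH–CH2Cl2, 0 °C → rt; then PPh3
Reagents that add atoms: dioxygen, O=O
Why: Proposed new method: Mn–H hydrogen-atom transfer to the CH2 terminus of the isopropenyl group gives a tertiary cyclopropylcarbinyl radical, the strained C3–Cb bond opens to the 1,3-diketone-stabilised C3 radical and a prenyl-type alkene, C3 adds to Cd of the endo C7 prenyl group (7-exo-trig, closing the seven-membered ring of the homoadamantane), the tertiary Cc radical adds back to Cb (5-exo-trig, so the cyclopropane C3/Ca/Cb has grown by Cd–Cc into the cyclopentane), and the exocyclic Me2C radical is trapped by O2 as in a Mukaiyama hydration, PPh3 reducing the hydroperoxide. The closest known reaction types are the thiyl-radical-catalysed vinylcyclopropane–alkene [3+2] annulation, which runs the same opening/addition/5-exo sequence, and the Mukaiyama hydration of 1,1-disubstituted alkenes; new is that a metal hydride starts the relay and oxygen ends it. C3 is fixed by the cage (only its endo face carries the tether), Cd by the alkene turning its CMe2 end toward the C4/C6 side and away from the C8 methyls and the benzoyl group, and Cb by closure with the Me2C terminus on the convex face of the cis-fused five-membered ring. All four diastereomers of the spirocyclopropane should converge, since both cyclopropane stereocentres become sp2 in the ring-opened radical. The step needs HAT at the 1,1-disubstituted alkene in preference to the trisubstituted prenyl and geranyl alkenes (less hindered terminus, irreversible strain-driven opening) and cyclisation faster than O2 capture of the C3 and Cc radicals, which the pre-organised endo prenyl group and the O2-lean atmosphere should secure.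

**Compound list**

1 | 5-methylhex-4-enal | CC(C)=CCCC=O | starting material
2 | but-3-en-2-one (methyl vinyl ketone) | CC(=O)C=C | starting material
3 | (S)-2-(3-methylbut-2-en-1-yl)-5-oxohexanal | CC(=O)CC[C@@H](CC=C(C)C)C=O | intermediate
4 | (S)-4-(3-methylbut-2-en-1-yl)cyclohex-2-en-1-one | O=C1CC[C@@H](CC=C(C)C)C=C1 | intermediate
5 | trimethyl{[(3S,4S)-3-methyl-4-(3-methylbut-2-en-1-yl)cyclohex-1-en-1-yl]oxy}silane (3,4-trans) | C[Si](C)(C)OC1=C[C@@H](C)[C@H](CC=C(C)C)CC1 | intermediate
6 | (S)-3-methyl-4-(3-methylbut-2-en-1-yl)cyclohex-2-en-1-one | O=C1C=C(C)[C@H](CC=C(C)C)CC1 | intermediate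
7 | (S)-3,3-dimethyl-4-(3-methylbut-2-en-1-yl)cyclohexan-1-one | O=C1CC[C@@H](CC=C(C)C)C(C)(C)C1 | intermediate
8 | dimethyl malonate | COC(=O)CC(=O)OC | starting material
9 | 2-methyl-2-vinyloxirane (racemic) | CC1(C=C)CO1 | starting material
10 | dimethyl 2-[(2E)-4-hydroxy-3-methylbut-2-en-1-yl]malonate | COC(=O)C(C/C=C(\C)CO)C(=O)OC | intermediate
11 | dimethyl 2-[(2E)-3-methyl-4-(methylsulfonyloxy)but-2-en-1-yl]malonate (allylic mesylate, not isolated) | COC(=O)C(C/C=C(\C)COS(C)(=O)=O)C(=O)OC | intermediate
12 | dimethyl 2-(prop-1-en-2-yl)cyclopropane-1,1-dicarboxylate (racemic) | COC(=O)C1(CC1C(C)=C)C(=O)OC | intermediate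
13 | 1-(methoxycarbonyl)-2-(prop-1-en-2-yl)cyclopropane-1-carboxylic acid (racemic, relative configuration not controlled) | COC(=O)C1(CC1C(C)=C)C(O)=O | intermediate
14 | methyl 1-(1H-benzotriazol-1-ylcarbonyl)-2-(prop-1-en-2-yl)cyclopropane-1-carboxylate | COC(=O)C1(CC1C(C)=C)C(=O)n1nnc2ccccc21 | intermediate
15 | methyl 1-{[(5R)-4,4-dimethyl-5-(3-methylbut-2-en-1-yl)-2-oxocyclohexyl]carbonyl}-2-(prop-1-en-2-yl)cyclopropane-1-carboxylate (ring C1 and cyclopropane centres as mixtures) | COC(=O)C1(CC1C(C)=C)C(=O)C2C[C@@H](CC=C(C)C)C(C)(C)CC2=O | intermediate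
16 | geranyl bromide, (2E)-1-bromo-3,7-dimethylocta-2,6-diene | CC(C)=CCC/C(C)=C/CBr | starting material
17 | methyl 1-{[(1S,5R)-1-geranyl-4,4-dimethyl-5-(3-methylbut-2-en-1-yl)-2-oxocyclohexyl]carbonyl}-2-(prop-1-en-2-yl)cyclopropane-1-carboxylate (acyl cis to prenyl; cyclopropane centres as mixture) | CC(C)=CCC/C(C)=C/C[C@]1(C(=O)C2(CC2C(C)=C)C(=O)OC)C[C@@H](CC=C(C)C)C(C)(C)CC1=O | intermediate
18 | 5-geranyl-8,8-dimethyl-7-(3-methylbut-2-en-1-yl)-2'-(prop-1-en-2-yl)spiro[bicyclo[3.3.1]nonane-3,1'-cyclopropane]-2,4,9-trione (H at C1, C7 prenyl endo, four cyclopropane diastereomers) | CC(C)=CCC/C(C)=C/C[C@]12C[C@@H](CC=C(C)C)C(C)(C)[C@H](C1=O)C(=O)C3(CC3C(C)=C)C2=O | intermediate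
19 | benzoyl chloride | O=C(Cl)c1ccccc1 | starting material
20 | 1-benzoyl-5-geranyl-8,8-dimethyl-7-(3-methylbut-2-en-1-yl)-2'-(prop-1-en-2-yl)spiro[bicyclo[3.3.1]nonane-3,1'-cyclopropane]-2,4,9-trione (C7 prenyl endo, four cyclopropane diastereomers) | CC(C)=CCC/C(C)=C/C[C@]12C[C@@H](CC=C(C)C)C(C)(C)[C@](C(=O)c3ccccc3)(C1=O)C(=O)C4(CC4C(C)=C)C2=O | intermediate
21 | tertiary hydroperoxide of 22 (C(Me)2OOH in place of C(Me)2OH, not isolated) | CC(C)=CCC/C(C)=C/C[C@@]12C[C@H]3C[C@H]4C(C)(C)[C@H](C(C)(C)OO)C[C@]4(C1=O)C(=O)[C@@](C(=O)c1ccccc1)(C2=O)C3(C)C | intermediate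
22 | CNP0164095.1 (1-benzoyl-5-geranyl homoadamantane trione with fused 2,2-dimethyl-3-(2-hydroxypropan-2-yl)cyclopentane) | CC(C)=CCC/C(C)=C/C[C@@]12C[C@H]3C[C@H]4C(C)(C)[C@H](C(C)(C)O)C[C@]4(C1=O)C(=O)[C@@](C(=O)c1ccccc1)(C2=O)C3(C)C | target

**Step count and risks**

Total steps: 14. Longest linear sequence: 10 (steps 1–5 and 10–14).

Step 14 (Proposed new method). What may go wrong: capture of the C3 or Cc radical by O2 before cyclisation, or competing hydrogen-atom transfer at the trisubstituted alkenes, leading to ring-opened or over-hydrated material. The fallback uses known chemistry and sets out from 20. Diphenyl disulfide (20 mol %) with AIBN in degassed benzene at 70 °C should run the thiyl-radical-catalysed vinylcyclopropane–alkene [3+2] annulation without oxygen and give the isopropenyl cage compound F1 through the same opening/7-exo/5-exo relay, ended by loss of the thiyl radical. Mukaiyama hydration of the 1,1-disubstituted alkene of F1 (Co(acac)2, PhSiH3, O2, i-PrOH; then PPh3) comes back to the route at 22.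

Step 12. What may go wrong: reversal of the Claisen closure by methoxide attack on the non-enolisable β-diketone, or opening of the activated cyclopropane by the enolate. The fallback sets out from 17 and replaces the reversible ester condensation by an irreversible acid chloride acylation. Me3SnOH (1,2-dichloroethane, 80 °C) should cleave the methyl ester to the keto acid F2. 1-Chloro-N,N,2-trimethylprop-1-en-1-amine should convert it under neutral conditions into the acid chloride F3. TMSOTf/Et3N then forms the silyl enol ether of the ring ketone in situ, which should be C-acylated intramolecularly. This comes back to the route at 18.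

Step 13. What may go wrong: slow or unselective acylation of the hindered bridgehead anion. The fallback sets out from 18 and changes acylation into aldol addition and oxidation. The bridgehead anion (LiTMP, THF, −78 °C) is trapped with the smaller electrophile benzaldehyde to give the bridgehead carbinol F4 (either carbinol epimer serves). Dess–Martin periodinane then oxidises it, coming back to the route at 20.

**Further compounds**

F1 | step 14 | isopropenyl analogue of 22 (C(Me)=CH2 in place of C(Me)2OH) | CC(C)=CCC/C(C)=C/C[C@@]12C[C@H]3C[C@H]4C(C)(C)[C@H](C(C)=C)C[C@]4(C1=O)C(=O)[C@@](C(=O)c1ccccc1)(C2=O)C3(C)C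
F2 | step 12 | carboxylic acid corresponding to methyl ester 17 | CC(C)=CCC/C(C)=C/C[C@]1(C(=O)C2(CC2C(C)=C)C(O)=O)C[C@@H](CC=C(C)C)C(C)(C)CC1=O
F3 | step 12 | acid chloride of F2 | CC(C)=CCC/C(C)=C/C[C@]1(C(=O)C2(CC2C(C)=C)C(Cl)=O)C[C@@H](CC=C(C)C)C(C)(C)CC1=O
F4 | step 13 | 1-[hydroxy(phenyl)methyl] analogue of 20 (bridgehead carbinol) | CC(C)=CCC/C(C)=C/C[C@]12C[C@@H](CC=C(C)C)C(C)(C)[C@](C(O)c3ccccc3)(C1=O)C(=O)C4(CC4C(C)=C)C2=O
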